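Take the amounts in the blue run. After 1.00 min, 65.0 % of the charge is gone but only 15.4 % is target.

| flask | starting material | temperature | remark | time |
|---|---|---|---|---|
| blue | 0.10 M | 82 °C | run made earlier |  |
| amber | 0.15 M | 99 °C | run made earlier |  |
| Sunday's | 0.20 M | 105 °C |  | 3.0 min |
| Friday's | 0.20 M | 90 °C |  | 3.0 min |
| Tuesday's | 0.20 M | 75 °C |  | 3.0 min |
| Wednesday's | 0.20 M |  | at 75 °C until 1.5 min, from then on at 105 °C | 3.0 min |

- blue (time / min: target / %, starting material / %): 1.00: 15.4, 35.0; 2.00: 22.2, 20.7; 3.00: 24.1, 13.2; 4.00: 26.7, 10.6; 5.00: 28.8, 7.8; 6.00: 27.2, 7.4; 8.00: 27.0, 5.9
- amber (time / min: target / %, starting material / %): 0.333: 20.3, 23.9; 0.667: 21.5, 13.4; 1.00: 23.3, 9.3; 1.33: 19.7, 10.0; 1.50: 21.2, 8.5; 2.00: 19.2, 5.1; 2.50: 17.0, 6.4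

(standard deviation of a reading: 1 percentage point)

- what was read earlier has a scatter of 1 percentage point, one standard deviation

1. which flask leads in amount of target, in percent of the starting material charged ("all alike" within 1.5 percentage points) (Sunday's / Friday's / Tuesday's / Wednesday's / all alike)
2. how much target is there at the end, in percent of the starting material charged: Sunday's
3. how much target is there at the end, in percent of the starting material charged: Friday's
4. how much target is there at the end, in percent of the starting material charged: Tuesday's
5. how much target is there at the end, in percent of the starting material charged: Wednesday's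

Build the flask up one process at a time, and begin with the main step, starting material to target. Alone it would turn every percent used into target, yet blue's share at that first reading is 23.7 %.

Now add a second route. In blue, the reciprocal of the fraction remaining, less one, at 2.00 min is twice its value at 1.00 min, so this route takes starting material in pairs. Its rate goes with [starting material] squared, while the rate into target goes with [starting material]. Divide one rate by the other and time drops out, leaving a selectivity factor that I call the split.

Get the split per molar from the first readings. Take one over the share, subtract one, and divide by the mean fraction remaining and by the charge. This gives 47.7 M⁻¹ for blue and 29.6 M⁻¹ for amber. Carry its logarithm in a straight line over temperature and multiply by the charge. Sunday's split, the pair route's rate over the rate into target at the start of the flask, is then 5.00. Friday's is 7.62 and Tuesday's 11.6.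

The target made when the fraction remaining has fallen to a given value is the logarithm of one plus the split, over one plus the split times that fraction, all divided by the split. Read the pair constant from the first readings in the same way, 18.6 M⁻¹ min⁻¹ for blue and 63.7 M⁻¹ min⁻¹ for amber. My reckoning leaves 13.0 % in Tuesday's and 4.78 % in Friday's. That gives 13.9 % for Tuesday's and 24.2 % for Friday's, and at most 35.8 % for Sunday's.

Last, add the fall of target. Compare the mean of amber's three target readings from 0.667 min to 1.33 min with the mean of its three from 1.50 min to 2.50 min; the means soften the scatter, and the reading is a fall of 0.117 min⁻¹. Take half that rate for Friday's, and let it rise at the same pace up to Sunday's. Friday's comes to 20.3 % and Sunday's to 20.6 %, about level, and both stand above Tuesday's. Sunday's figure counts the charge as fully used, so it is a ceiling, and I lean to Friday's as the leader. Wednesday's spends its last 1.50 min at 105 °C, where my fall keeps 75.8 % of the target, less than the 84.0 % that Friday's keeps over its whole time. Supposing Wednesday's makes about what Friday's makes, I put Wednesday's below Friday's.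

The forecast differs from this: it names Tuesday's and gives 12 %, 23 %, 26 % and 18 % for Sunday's, Friday's, Tuesday's and Wednesday's, with the words “Tuesday's: 88% conversion, little loss, about 26”.

The flasks give 9.97 % for Sunday's, 18.7 % for Friday's, 14.2 % for Tuesday's and 12.1 % for Wednesday's, so Friday's leads.

    2 starting material → self-condensation product (k = 0.200 M⁻¹ s⁻¹, Ea = 77.0 kJ mol⁻¹)
    starting material ⇌ target (K = 3.00, k = 0.0100 s⁻¹, Ea = 97.0 kJ mol⁻¹, ΔH = −43.0 kJ mol⁻¹)
    (constants at 90 °C)

Tuesday's split of 11.6 gave 13.9 %, against the 14.2 % found. Now take the neighbouring flask, Sunday's with 0.050 M of starting material. Its split is a quarter of Sunday's, 1.25. The same logarithm and Sunday's fall give 37.3 %. At 3.00 min that flask holds 24.6 % of target, with 12.7 % of starting material remaining.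

The numbers in the tables are calculated with made-up constants; noise was put on by code.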